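The runs are calculated for an exercise, noise included.

The time of reading separates the two flasks: Friday's is stopped at 4.0 h and Sunday's at 1.0 h, from the same charge. In each, a racemate of left-handed and right-handed substrate couples with the coupling partner under a single-handed catalyst.

| setting | north-west | south-west | north-east | Friday's | Sunday's |
|---|---|---|---|---|---|
| left-handed substrate | 16 mM | 16 mM | 8 mM | 16 mM | 16 mM |
| right-handed substrate | 16 mM | 16 mM | 8 mM | 16 mM | 16 mM |
| coupling partner | 67 mM | 110 mM | 48 mM | 48.0 mM | 48.0 mM |
| free catalyst | 1.8 mM | 1.8 mM | 1.8 mM | 1.8 mM | 1.8 mM |
| remark | run made earlier | run made earlier | run made earlier |  |  |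
| time |  |  |  | 4.0 h | 1.0 h |

| run | time / h | left-handed product / % | right-handed product / % |
|---|---|---|---|
| north-west | 0.200 | 3.7 | 2.6 |
| north-west | 0.333 | 5.8 | 2.5 |
| north-west | 0.667 | 11.0 | 10.8 |
| north-west | 1.33 | 18.4 | 16.1 |
| north-west | 2.50 | 24.3 | 24.7 |
| south-west | 0.500 | 15.9 | 10.3 |
| south-west | 1.00 | 20.0 | 20.7 |
| south-west | 1.33 | 24.8 | 22.5 |
| south-west | 2.00 | 30.0 | 28.5 |
| south-west | 2.50 | 32.9 | 34.2 |
| north-east | 0.200 | 6.0 | 1.4 |
| north-east | 0.333 | 9.0 | 3.7 |
| north-east | 0.667 | 10.7 | 7.8 |
| north-east | 1.33 | 18.1 | 16.5 |
| north-east | 2.50 | 25.5 | 25.7 |

(readings scatter by 1 percentage point)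

- free catalyst is single-handed; left-handed substrate and right-handed substrate are mirror images of each other, charged as a racemate, each of them at the stated concentration
- an excess is the difference of the two amounts in percent of their sum
- an excess is below zero if the other one leads

* which one finishes higher in excess of left-handed product over right-handed product in the product ("neither" within 2 percentage points) (Friday's / Sunday's / neither)
* excess of left-handed product over right-handed product in the product at the end, Friday's
* excess of left-handed product over right-handed product in the product at the end, Sunday's

I first ask which input must be known well. The partner charge seems not to be one: at 1.33 h the excess reads 6.67% at [coupling partner] = 67 mM and 4.86% at 110 mM. The north-east run, with 8 mM of each substrate, reads 4.62%. Each is a difference of two readings with a scatter of 1 percentage point, so I take the spread for scatter. Time does matter: summing the products over the runs read at each time, the excess falls from 41.0% at 0.333 h to 5.33% at 1.33 h.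

I assume a first-order fall, which integrates to an excess halved in each equal interval. That interval is the fading half-time, here 0.339 h. Its weak point is the small late excess, but Sunday's time lies inside the two pooled readings, so there I interpolate. Friday's lies 10.8 half-times out, so a modest error leaves it near zero. I reckon 10.5% for Sunday's and 0.0226% for Friday's.

The forecast, on a lead that “fades with time and conversion”, names Sunday's, with −0.5% for Friday's (−4% to 3%) and 7% for Sunday's (2% to 14%).

The flasks give 0.554% for Friday's and 10.8% for Sunday's, so Sunday's finishes higher.

    free catalyst + left-handed substrate ⇌ catalyst intermediate A (K = 60.9 M⁻¹, k = 3.50 M⁻¹ s⁻¹)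
    free catalyst + right-handed substrate ⇌ catalyst intermediate B (K = 102 M⁻¹, k = 96.2 M⁻¹ s⁻¹)
    coupling partner + catalyst intermediate A → free catalyst + left-handed product (k = 0.118 M⁻¹ s⁻¹)
    coupling partner + catalyst intermediate B → free catalyst + right-handed product (k = 0.00817 M⁻¹ s⁻¹)
    left-handed product ⇌ right-handed product (k = 7.65 × 10⁻⁴ s⁻¹)
    coupling partner → decomposition product (k = 6.71 × 10⁻⁷ s⁻¹)
    2 free catalyst ⇌ resting dimer, settled at all times (K = 540 M⁻¹)

With 0.339 h, my 10.5% stands against 10.8% on Sunday's flask, and the gap to Friday's comes from the time. The fading is mainly kinetic control giving way to thermodynamic control: without the turning of left-handed product into right-handed product, both ways, Sunday's excess reads 73.6% instead of 10.8%. Friday's flask read at 1.5 h gets 3.76% from the half-time; the computed value is 5.91%, higher, so by that time the excess has fallen less than my half-time says.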